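Readings and results come from a simulation with made-up constants, and the scatter is random.

We had to choose a temperature plan for a run of 6.0 min, and two of us disagreed.

| flask | starting material | solid reagent | catalyst | temperature | remark | time |
|---|---|---|---|---|---|---|
| Saturday's | 0.31 M | 2.5 equiv | 1 mol% | 52 °C | run made earlier |  |
| Monday's | 0.48 M | 2.5 equiv | 1 mol% | 80 °C | run made earlier |  |
| theta | 0.22 M | 2.50 equiv | 1 mol% | 90 °C |  | 6.0 min |
| zeta | 0.22 M | 2.50 equiv | 1 mol% | 40 °C |  | 6.0 min |
| beta | 0.22 M | 2.50 equiv | 1 mol% |  | at 90 °C until 3.0 min, from then on at 40 °C | 6.0 min |
| alpha | 0.22 M | 2.50 equiv | 1 mol% | 65 °C |  | 6.0 min |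

| Saturday's: time / min | Saturday's: target / % | Monday's: time / min | Monday's: target / % |
|---|---|---|---|
| 10.0 | 18.3 | 1.33 | 4.0 |
| 20.0 | 24.9 | 3.00 | 7.0 |
| 30.0 | 23.9 | 6.00 | 8.9 |
| 40.0 | 19.9 | 10.0 | 9.0 |

(standard deviation of a reading: 0.5 percentage points)
- as a solid, counted per litre of solution: solid reagent
- reactions considered so far: starting material + partner <-> isomer of the product; target + catalyst <-> isomer of the product + catalyst; starting material + partner <-> target; solid reagent <-> partner
- at the start none of the solid reagent is in solution
* the flask with the highest amount of target, in percent of the starting material charged ("all alike" if they lie within 1.5 percentage points) (theta / zeta / beta / alpha / all alike)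
* final target, as a percentage of the starting material charged, in theta
* final target, as a percentage of the starting material charged, in zeta
* final target, as a percentage of the starting material charged, in beta
* final target, as a percentage of the starting material charged, in alpha

Starting material takes up partner, which dissolves from the solid reagent, and gives target; the catalyst turns target into isomer of the product. So follow one molecule of target. At each moment it stays or leaves, by the catalyst to isomer of the product or back to starting material + partner, and k, the chance per minute of leaving by either way, acts as a pseudo-first-order constant at a given temperature and amount of catalyst. A molecule born mid-run has the keeping chance S, which is e raised to minus k times the time it still has to wait.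

At the top of a curve loss equals birth at that moment, and that birth is not read here, so I put the early birth rate in its place and divide it by the top; the quotient is a rough stand-in for k, not k itself. Monday's run gives the stand-in 0.334 min⁻¹, and Saturday's gives 0.0735 min⁻¹; both are readings with their scatter. The catalyst follows the starting material at fixed loading, but the way back to starting material + partner needs no catalyst; as a rough step I still scale each to 0.22 M, which gives 0.153 min⁻¹ at 80 °C and 0.0522 min⁻¹ at 52 °C.

The first chemist argued for cold. Over 3.00 min of waiting, S is 0.855 at 52 °C, and zeta is cooler still, whereas S stays under 0.632 in theta, which is hotter than Monday's. So zeta, or beta cooled early, should win.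

The second argued for warmth: the target must first be born. Saturday's early rate of 0.0183 min⁻¹ gives 11.0% in 6.0 min, and zeta is cooler than that run. My figure lies below the forecast's value for zeta. For alpha, whose temperature lies near the middle of the two runs, I take the geometric middle of the constants, and S is 0.765.

The forecast takes the warm side: alpha first, with 12% in theta, 11.5% in zeta, 14.5% in beta and 15.5% in alpha. In its words, “Alpha is narrowly highest, but uncertain against beta.”

    starting material + partner ⇌ isomer of the product (K = 830 M⁻¹, k = 0.0598 M⁻¹ s⁻¹, Ea = 54.0 kJ mol⁻¹, ΔH = −16.0 kJ mol⁻¹)
    target + catalyst ⇌ isomer of the product + catalyst, rate k2*[catalyst]*[target] forward; the back reaction follows from the equilibrium constant (k = 1.71 M⁻¹ s⁻¹, Ea = 51.0 kJ mol⁻¹)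
    starting material + partner ⇌ target (K = 13.0 M⁻¹, k = 0.289 M⁻¹ s⁻¹, Ea = 68.0 kJ mol⁻¹, ΔH = −29.0 kJ mol⁻¹)
    solid reagent ⇌ partner, rate k4*(cs4 - [partner]) while solid is left; crystals form when [partner] > cs4 (solubility = 44.0 mM, k = 0.0119 s⁻¹)
    (constants at 90 °C)

Alpha gave 20.2%, more than theta's 12.9%, zeta's 7.51% and beta's 14.0%. In theta, where my estimate put S under 0.632, target went from 11.8% at 3.00 min to 12.9% at 6.00 min, while isomer of the product rose from 14.0% at 3.00 min to 34.7% at 6.00 min. The cold view holds for long runs: at 60.0 min, zeta held 28.7% and beta 25.8%, against alpha's 4.58%. For beta's neighbour with 0.55 M of starting material, the same rough scaling of Monday's reading at 80 °C gives a k of 0.383 min⁻¹ as an estimate for the hot stage, so S comes to 0.563 for a molecule born mid-way through that stage; that flask held 6.69% target.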